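The numbers of this flask are those of an exercise; the rest is arithmetic.

If I want the length of a chain in this flask, I count turnovers: the monomer units one chain has taken up since it began.

free monomer 30 mM; transfer agent 0.300 mM; pre-initiator 0.60 mM; impurity 60 µM; time 30 min

- average number of monomer units in a chain (chains begun, living or dead) at 30 min
- part of the free monomer that has reacted at 30 min

- the average divides the monomer in chains by the number of chains begun, living and dead together
- run time (flask): 30 min

    initiator + impurity → spent initiator (k1 = 45000 L mol⁻¹ min⁻¹)
    pre-initiator → initiator (k2 = 0.017 min⁻¹)
    living end + transfer agent → dead chain (k3 = 47 L mol⁻¹ min⁻¹)
    free monomer + living end → monomer in chains + living end, rate k4*[living end]*[free monomer] (k4 = 24 L mol⁻¹ min⁻¹)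
    free monomer + initiator → living end + monomer in chains (k5 = 65 L mol⁻¹ min⁻¹)

One living end adds monomer at 0.720 min⁻¹ with free monomer at its charge. This is the turnover rate, monomer units per living end per minute, a pseudo-first-order constant.

Next I count the chains. The pre-initiator slowly gives initiator, 0.240 mM by the asked time, and the impurity destroys initiator. Its charge is smaller than that, so I take it off whole and have 0.180 mM of chains begun. The half-life of the pre-initiator, 40.8 min, is longer than the run, so chains begin fairly evenly and I take the average chain to be half the run old. With the unit that starts it, that gives 11.8 units.

The weak link is that a chain stopped by the transfer agent does not grow for its whole age. With the transfer agent at its charge, a living end is stopped at 0.0141 min⁻¹, so I reckon the average chain has grown for 13.5 min. I commit to a dp of 10.7, and over my chains that is a conversion of 6.43 %.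

The forecast gives a dp of 9.5, lower than mine, and a conversion of 5.7 %, and pictures “most chains still living because transfer is slow”.

The simulation gives a dp of 9.69 and a conversion of 5.73 %, so the forecast holds and my dp stands high.

The half-life of free monomer by the growth step at the asked time, 200 min, is long against the run. With 94 % of the charge left at the asked time, the turnover rate has eased from 0.720 min⁻¹ to 0.677 min⁻¹. A run that could show the forecast wrong lies further off: the dp of this flask has moved by 0.969 with free monomer at 26.9 mM or 33.1 mM, or with the reading at 26.4 min or 33.6 min.

For the same flask left until 12 min, the turnover rate and transfer give a dp of 5.14. The simulation gives 4.75.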